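**Retrosynthetic overview**

- The plan rests on one feature: the target is the (2R,3R)-dihydrokaempferol skeleton carrying prenyl groups at C8 of ring A (para to the C5 oxygen) and at C3' of ring B (ortho to the C4' oxygen). Both carbons can be reached from those oxygens by [3,3] shifts.
- The C8–CH2 and C3'–CH2 bonds are therefore cut together, back to a 5-O-prenyl, 4'-O-(1,1-dimethylallyl) bis-ether whose 7-hydroxyl is held as a triisopropylsilyl ether.
- That bis-ether comes from dihydrokaempferol by 7-O-silylation, copper-catalysed 4'-O-tert-propargylation, Mitsunobu 5-O-prenylation and semihydrogenation of the alkyne.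
- No ring is formed in the route: rings A, B and C and both stereocentres (C2, C3) are taken intact from the chiral pool, and the silyl group is removed last.

Key step: step 6

Remark: the ring-B Claisen shift is assumed to need more heat than the europium-assisted ring-A relay, so step 6 is staged at two temperatures in one flask.

**Route**

Step 1
Reactants: 1 (2R,3R)-dihydrokaempferol
Product: 2 (2R,3R)-3,5-dihydroxy-2-(4-hydroxyphenyl)-7-(triisopropylsilyloxy)chroman-4-one
Conditions: TIPSCl (1.05 equiv), imidazole, DMF, −20 to 0 °C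
Reagents that add atoms: triisopropylsilyl chloride, CC(C)[Si](Cl)(C(C)C)C(C)C
Why: Selective O-silylation; the 7-hydroxyl, para to the C4 carbonyl, is the most acidic and least hindered phenol, so one equivalent of the bulky chloride should take it ahead of the 4'-phenol, the hydrogen-bonded 5-phenol and the secondary 3-alcohol.

Step 2
Reactants: 3 2-methylbut-3-yn-2-ol
Product: 4 methyl 2-methylbut-3-yn-2-yl carbonate
Conditions: n-BuLi (1.0 equiv), THF, −78 °C; then ClCO2Me, −78 °C to rt
Reagents that add atoms: methyl chloroformate, COC(=O)Cl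
Why: O-acylation of the lithium alkoxide of a tertiary propargylic alcohol with a chloroformate (carbonate formation) is routine and leaves the alkyne C–H untouched at one equivalent of base.

Step 3
Reactants: 2 (2R,3R)-3,5-dihydroxy-2-(4-hydroxyphenyl)-7-(triisopropylsilyloxy)chroman-4-one; 4 methyl 2-methylbut-3-yn-2-yl carbonate
Product: 5 (2R,3R)-3,5-dihydroxy-2-[4-(2-methylbut-3-yn-2-yloxy)phenyl]-7-(triisopropylsilyloxy)chroman-4-one
Conditions: CuCl2·2H2O (1 mol%), DBU (1.2 equiv), MeCN, −5 to 0 °C, argon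
Reagents that add atoms: none
Why: Copper-catalysed propargylic etherification of a phenol through a copper acetylide/allenylidene gives the tertiary aryl propargyl ether; the free 4'-phenol should react ahead of the chelated 5-phenol and the 3-alcohol, and low temperature under argon protects the base-sensitive ring C.

Step 4
Reactants: 5 (2R,3R)-3,5-dihydroxy-2-[4-(2-methylbut-3-yn-2-yloxy)phenyl]-7-(triisopropylsilyloxy)chroman-4-one; 6 3-methylbut-2-en-1-ol
Product: 7 (2R,3R)-3-hydroxy-5-(3-methylbut-2-en-1-yloxy)-2-[4-(2-methylbut-3-yn-2-yloxy)phenyl]-7-(triisopropylsilyloxy)chroman-4-one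
Conditions: PPh3 (1.5 equiv), DIAD (1.5 equiv), THF, 0 °C to rt
Reagents that add atoms: none
Why: Mitsunobu etherification; the primary allylic alcohol is activated faster than the hindered secondary 3-alcohol, and the only remaining phenol (5-OH) displaces it by SN2 at the CH2 terminus, giving the normal prenyl ether without base.

Step 5
Reactants: 7 (2R,3R)-3-hydroxy-5-(3-methylbut-2-en-1-yloxy)-2-[4-(2-methylbut-3-yn-2-yloxy)phenyl]-7-(triisopropylsilyloxy)chroman-4-one
Product: 8 (2R,3R)-3-hydroxy-2-[4-(2-methylbut-3-en-2-yloxy)phenyl]-5-(3-methylbut-2-en-1-yloxy)-7-(triisopropylsilyloxy)chroman-4-one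
Conditions: H2 (1 atm), Pd on CaCO3 poisoned with Pb(OAc)2, quinoline, EtOAc, rt, stopped at one equivalent of H2
Reagents that add atoms: none
Why: Lindlar semihydrogenation takes the terminal alkyne to the vinyl group much faster than it touches the trisubstituted prenyl alkene, the aryl ketone or the silyl ether; the heat-sensitive tertiary allyl ether is kept below 30 °C and used directly.

Step 6
Reactants: 8 (2R,3R)-3-hydroxy-2-[4-(2-methylbut-3-en-2-yloxy)phenyl]-5-(3-methylbut-2-en-1-yloxy)-7-(triisopropylsilyloxy)chroman-4-one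
Product: 13 (2R,3R)-3,5-dihydroxy-2-[4-hydroxy-3-(3-methylbut-2-en-1-yl)phenyl]-8-(3-methylbut-2-en-1-yl)-7-(triisopropylsilyloxy)chroman-4-one, via C6 reverse-prenyl dienone 9 (not isolated), via C8 prenyl dienone 10 (not isolated), via 8-prenyl ring-B tert-allyl ether 11 (not isolated), via ring-B dienone 12 (not isolated)
Conditions: Eu(fod)3 (10 mol%), PhMe, 60 °C, then 100 °C
Reagents that add atoms: none
Why: Trivalent europium in Eu(fod)3, chelated between the C4 carbonyl oxygen and the C5 ether oxygen, weakens the O5–CH2 bond and lets an aromatic Claisen [3,3] shift deliver the allyl unit to C6, the only open ortho carbon, as the 1,1-dimethylallyl dienone 9; a Cope [3,3] shift across C6–C7=C8 then carries it to C8 as dienone 10, and enolisation returns the chelated 5-phenol in 11. On further warming the tertiary allyl aryl ether of ring B undergoes its own chair-like Claisen shift to C3' (dienone 12) and enolises to the 4'-phenol 13. The closest known reaction types are the europium-catalysed Claisen–Cope relay of 5-O-prenylflavonoids to 8-C-prenylflavonoids and the ortho-Claisen rearrangement of aryl 1,1-dimethylallyl ethers. No ring is closed and no stereocentre is created, and the neutral, weakly Lewis acidic medium should leave C2, C3 and the α-ketol untouched. The step needs C8 over C6 on ring A, which the fast Cope shift away from the C6 carbon crowded by the neighbouring 7-O-triisopropylsilyl group should secure, and ortho delivery on ring B, which is enforced because the para carbon C1' is substituted. Both side chains should emerge as normal prenyl groups because the allyl termini invert twice on ring A starting from the normal ether and once on ring B starting from the reversed ether.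

Step 7
Reactants: 13 (2R,3R)-3,5-dihydroxy-2-[4-hydroxy-3-(3-methylbut-2-en-1-yl)phenyl]-8-(3-methylbut-2-en-1-yl)-7-(triisopropylsilyloxy)chroman-4-one
Product: 14 lespedezaflavanone C, (2R,3R)-3,5,7-trihydroxy-2-[4-hydroxy-3-(3-methylbut-2-en-1-yl)phenyl]-8-(3-methylbut-2-en-1-yl)chroman-4-one
Conditions: HF·pyridine, pyridine, THF, 0 °C
Reagents that add atoms: none
Why: Fluoride-mediated cleavage of an aryl silyl ether; the pyridine-buffered medium forms no free phenoxide that could open ring C at C2, and is too weakly acidic to cyclise the ortho-prenyl phenol to a chroman.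

**Compound list**

1 | (2R,3R)-dihydrokaempferol | Oc1ccc([C@H]2Oc3cc(O)cc(O)c3C(=O)[C@@H]2O)cc1 | starting material
2 | (2R,3R)-3,5-dihydroxy-2-(4-hydroxyphenyl)-7-(triisopropylsilyloxy)chroman-4-one | Oc1ccc([C@H]2Oc3cc(O[Si](C(C)C)(C(C)C)C(C)C)cc(O)c3C(=O)[C@@H]2O)cc1 | intermediate
3 | 2-methylbut-3-yn-2-ol | CC(C)(O)C#C | starting material
4 | methyl 2-methylbut-3-yn-2-yl carbonate | COC(=O)OC(C)(C)C#C | intermediate
5 | (2R,3R)-3,5-dihydroxy-2-[4-(2-methylbut-3-yn-2-yloxy)phenyl]-7-(triisopropylsilyloxy)chroman-4-one | C#CC(C)(C)Oc1ccc([C@H]2Oc3cc(O[Si](C(C)C)(C(C)C)C(C)C)cc(O)c3C(=O)[C@@H]2O)cc1 | intermediate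
6 | 3-methylbut-2-en-1-ol | CC(C)=CCO | starting material
7 | (2R,3R)-3-hydroxy-5-(3-methylbut-2-en-1-yloxy)-2-[4-(2-methylbut-3-yn-2-yloxy)phenyl]-7-(triisopropylsilyloxy)chroman-4-one | C#CC(C)(C)Oc1ccc([C@H]2Oc3cc(O[Si](C(C)C)(C(C)C)C(C)C)cc(OCC=C(C)C)c3C(=O)[C@@H]2O)cc1 | intermediate
8 | (2R,3R)-3-hydroxy-2-[4-(2-methylbut-3-en-2-yloxy)phenyl]-5-(3-methylbut-2-en-1-yloxy)-7-(triisopropylsilyloxy)chroman-4-one | C=CC(C)(C)Oc1ccc([C@H]2Oc3cc(O[Si](C(C)C)(C(C)C)C(C)C)cc(OCC=C(C)C)c3C(=O)[C@@H]2O)cc1 | intermediate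
9 | (2R,3R)-3-hydroxy-6-(2-methylbut-3-en-2-yl)-2-[4-(2-methylbut-3-en-2-yloxy)phenyl]-7-(triisopropylsilyloxy)-2,3-dihydro-4H-chromene-4,5(6H)-dione (C6 configuration undefined) | C=CC(C)(C)Oc1ccc([C@H]2OC3=C(C(=O)[C@@H]2O)C(=O)C(C(C)(C)C=C)C(O[Si](C(C)C)(C(C)C)C(C)C)=C3)cc1 | intermediate
10 | (2R,3R)-3-hydroxy-8-(3-methylbut-2-en-1-yl)-2-[4-(2-methylbut-3-en-2-yloxy)phenyl]-7-(triisopropylsilyloxy)-2,3-dihydro-4H-chromene-4,5(8H)-dione (C8 configuration undefined) | C=CC(C)(C)Oc1ccc([C@H]2OC3=C(C(=O)[C@@H]2O)C(=O)C=C(O[Si](C(C)C)(C(C)C)C(C)C)C3CC=C(C)C)cc1 | intermediate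
11 | (2R,3R)-3,5-dihydroxy-8-(3-methylbut-2-en-1-yl)-2-[4-(2-methylbut-3-en-2-yloxy)phenyl]-7-(triisopropylsilyloxy)chroman-4-one | C=CC(C)(C)Oc1ccc([C@H]2Oc3c(CC=C(C)C)c(O[Si](C(C)C)(C(C)C)C(C)C)cc(O)c3C(=O)[C@@H]2O)cc1 | intermediate
12 | (2R,3R)-3,5-dihydroxy-8-(3-methylbut-2-en-1-yl)-2-[3-(3-methylbut-2-en-1-yl)-4-oxocyclohexa-1,5-dien-1-yl]-7-(triisopropylsilyloxy)chroman-4-one (C3' configuration undefined) | CC(C)=CCC1C=C([C@H]2Oc3c(CC=C(C)C)c(O[Si](C(C)C)(C(C)C)C(C)C)cc(O)c3C(=O)[C@@H]2O)C=CC1=O | intermediate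
13 | (2R,3R)-3,5-dihydroxy-2-[4-hydroxy-3-(3-methylbut-2-en-1-yl)phenyl]-8-(3-methylbut-2-en-1-yl)-7-(triisopropylsilyloxy)chroman-4-one | CC(C)=CCc1cc([C@H]2Oc3c(CC=C(C)C)c(O[Si](C(C)C)(C(C)C)C(C)C)cc(O)c3C(=O)[C@@H]2O)ccc1O | intermediate
14 | lespedezaflavanone C, (2R,3R)-3,5,7-trihydroxy-2-[4-hydroxy-3-(3-methylbut-2-en-1-yl)phenyl]-8-(3-methylbut-2-en-1-yl)chroman-4-one | CC(C)=CCc1cc([C@H]2Oc3c(CC=C(C)C)c(O)cc(O)c3C(=O)[C@@H]2O)ccc1O | target

**Step count**

Total steps: 7. Longest linear sequence: 6 (steps 1, 3, 4, 5, 6, 7 from dihydrokaempferol).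

**Steps most likely to fail**

1. Step 6 (tandem rearrangement). The C6 dienone may enolise before the Cope shift and leave a reversed prenyl group at C6. The tertiary allyl ether of ring B may ionise and lose isoprene at the temperature its shift needs, or the two events may not reach completion under one set of conditions. Fallback: the two rearrangements are run apart. Setting out from 7, whose propargyl ether is inert at 60 °C, Eu(fod)3 (10 mol%) in CHCl3 at 60 °C should perform the ring-A relay alone and give (2R,3R)-3,5-dihydroxy-8-(3-methylbut-2-en-1-yl)-2-[4-(2-methylbut-3-yn-2-yloxy)phenyl]-7-(triisopropylsilyloxy)chroman-4-one F1, which can be purified from any C6 isomer. Semihydrogenation under the conditions of step 5 should then give 11, now isolated, and heating 11 alone in PhMe at 110 °C (thermal Claisen shift, no Lewis acid) should give 13, where the route is rejoined.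

2. Step 4 (Mitsunobu etherification). The phosphonium reagent may also activate the free 3-alcohol, leading to dehydration across C2–C3. The chelated 5-phenol may also react so slowly that the reduced azodicarboxylate is alkylated instead. Fallback: the 3-alcohol is masked first. From 5, TESCl and imidazole in DMF at 0 °C should silylate the secondary alcohol ahead of the chelated phenol and give (2R,3R)-5-hydroxy-2-[4-(2-methylbut-3-yn-2-yloxy)phenyl]-3-(triethylsilyloxy)-7-(triisopropylsilyloxy)chroman-4-one F2. Mitsunobu reaction with 6 (PPh3, DIAD, THF) should give (2R,3R)-5-(3-methylbut-2-en-1-yloxy)-2-[4-(2-methylbut-3-yn-2-yloxy)phenyl]-3-(triethylsilyloxy)-7-(triisopropylsilyloxy)chroman-4-one F3. AcOH/THF/H2O at rt should then cleave the alkyl triethylsilyl ether while the aryl triisopropylsilyl ether and both allyl-type ethers stay, returning to 7.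

3. Step 3 (copper-catalysed propargylation). Under DBU the 4'-phenoxide may open ring C at C2–O1 and epimerise C2, the α-ketol may be oxidised toward the flavonol by copper and adventitious air, and the 7-O-silyl group may be lost. Fallback: the tertiary allyl ether is installed directly without amine base. From 2, Pd(PPh3)4 (2 mol%) and methyl 2-methylbut-3-en-2-yl carbonate F4 (made from commercial 2-methylbut-3-en-2-ol with n-BuLi and ClCO2Me as in step 2) in THF at 0 °C should give, by decarboxylative allylic etherification at the more substituted allyl terminus, (2R,3R)-3,5-dihydroxy-2-[4-(2-methylbut-3-en-2-yloxy)phenyl]-7-(triisopropylsilyloxy)chroman-4-one F5. Mitsunobu reaction of F5 with 6 as in step 4 should then give 8 directly, so that step 5 is not needed.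

**Further compounds**

F1 | step 6 | (2R,3R)-3,5-dihydroxy-8-(3-methylbut-2-en-1-yl)-2-[4-(2-methylbut-3-yn-2-yloxy)phenyl]-7-(triisopropylsilyloxy)chroman-4-one | C#CC(C)(C)Oc1ccc([C@H]2Oc3c(CC=C(C)C)c(O[Si](C(C)C)(C(C)C)C(C)C)cc(O)c3C(=O)[C@@H]2O)cc1
F2 | step 4 | (2R,3R)-5-hydroxy-2-[4-(2-methylbut-3-yn-2-yloxy)phenyl]-3-(triethylsilyloxy)-7-(triisopropylsilyloxy)chroman-4-one | C#CC(C)(C)Oc1ccc([C@H]2Oc3cc(O[Si](C(C)C)(C(C)C)C(C)C)cc(O)c3C(=O)[C@@H]2O[Si](CC)(CC)CC)cc1
F3 | step 4 | (2R,3R)-5-(3-methylbut-2-en-1-yloxy)-2-[4-(2-methylbut-3-yn-2-yloxy)phenyl]-3-(triethylsilyloxy)-7-(triisopropylsilyloxy)chroman-4-one | C#CC(C)(C)Oc1ccc([C@H]2Oc3cc(O[Si](C(C)C)(C(C)C)C(C)C)cc(OCC=C(C)C)c3C(=O)[C@@H]2O[Si](CC)(CC)CC)cc1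
F4 | step 3 | methyl 2-methylbut-3-en-2-yl carbonate | COC(=O)OC(C)(C)C=C
F5 | step 3 | (2R,3R)-3,5-dihydroxy-2-[4-(2-methylbut-3-en-2-yloxy)phenyl]-7-(triisopropylsilyloxy)chroman-4-one | C=CC(C)(C)Oc1ccc([C@H]2Oc3cc(O[Si](C(C)C)(C(C)C)C(C)C)cc(O)c3C(=O)[C@@H]2O)cc1
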